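If we take full target as the zero of our scale, the question for this flask turns round: what has to be true for it to end anywhere but at the shortfall the earlier runs show?

| flask | starting material | coupling partner | protic impurity | free catalyst | remark | time |
|---|---|---|---|---|---|---|
| Tuesday's | 34 mM | 1.2 equiv (in portions, 2) | 3.4 mM | 0.07 mol% | run made earlier; portions every 2.0 h |  |
| Wednesday's | 34 mM | 1.2 equiv (in portions, 2) | 3.4 mM | 0.11 mol% | run made earlier; portions every 2.0 h |  |
| Thursday's | 17 mM | 1.2 equiv (in portions, 2) | 3.4 mM | 0.14 mol% | run made earlier; portions every 2.0 h |  |
| flask | 34 mM | 1.20 equiv (in portions, 2) | 3.40 mM | 0.14 mol% | the portions of coupling partner follow each other after 2.0 h, the first at the start | 5.0 d |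

| run | time / d | starting material / % | target / % |
|---|---|---|---|
| Tuesday's | 0.417 | 20.3 | 69.3 |
| Tuesday's | 1.25 | 0 | 90.0 |
| Tuesday's | 2.50 | 0 | 90.0 |
| Tuesday's | 4.00 | 0 | 90.2 |
| Tuesday's | 5.00 | 0 | 89.8 |
| Wednesday's | 0.417 | 3.7 | 86.7 |
| Wednesday's | 1.25 | 0.1 | 89.8 |
| Wednesday's | 2.50 | 0 | 89.2 |
| Wednesday's | 4.00 | 0 | 90.6 |
| Wednesday's | 5.00 | 0.4 | 90.1 |
| Thursday's | 0.417 | 0 | 79.8 |
| Thursday's | 1.25 | 0.1 | 80.1 |
| Thursday's | 2.50 | 0.1 | 79.4 |
| Thursday's | 4.00 | 0 | 79.6 |
| Thursday's | 5.00 | 0 | 79.5 |

(scatter of a reading: 0.3 percentage points)

- the analysis behind the earlier runs scatters by 0.3 percentage points, standard deviation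
- the reaction counts as stopped when no species that holds the starting material changes by six tenths of a point or more over the second half of the time

- the state of affairs at 5.0 d: stopped, and by what, or still going (all of the starting material has reacted / it is still moving / no working catalyst is left / the coupling partner has run out first / forward and back rates have come level)
- how much of the starting material has reacted by 5.0 d
- how much target there is at 5.0 d, in percent of the starting material charged

Tuesday's run ended at 89.8% target with 0% starting material, which is 3.47 mM short. Thursday's run, with half the starting material, ended at 79.5%, which is 3.48 mM short. Both shortfalls read close to the protic impurity charged in each run, 3.4 mM, so we count it as costing starting material one for one. Counting coupling partner one for one as well, we then let target exceed neither one minus the ratio of protic impurity to starting material, nor the equivalents of coupling partner. In this flask the smaller of the two is 90.0%, and that smaller one is our ceiling on target. For Thursday's run the same reckoning gives 80.0%.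

With this charge of protic impurity, we look at two ways for this flask to end otherwise: too little coupling partner, or a catalyst that stops early. It has 1.20 equiv of coupling partner, more than the ceiling asks for. Tuesday's run, with half this flask's loading, read 0% starting material at 1.25 d, well inside 5.0 d. So we expect this flask to stop at the ceiling. On a repeat, the sum to watch is starting material plus target, which on Tuesday already read 89.6% at 0.417 d.

The forecast agrees: all of the starting material has reacted, conversion 100%, target 90%. Its ground: “Catalyst loading changes the rate but not the plateau”.

The flask gives 90.0% target at 5.0 d, with 100% conversion: all of the starting material has reacted.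

coupling partner + free catalyst → catalyst intermediate A (k = 382 M⁻¹ min⁻¹); catalyst intermediate D ⇌ free catalyst + target (K = 0.0203 M, k = 19.7 min⁻¹); catalyst intermediate C ⇌ catalyst intermediate D (K = 0.486, k = 20.6 min⁻¹); starting material + protic impurity → quenched substrate (k = 3.24 M⁻¹ min⁻¹); catalyst intermediate A ⇌ catalyst intermediate B (K = 1.43, k = 18.3 min⁻¹); starting material + catalyst intermediate B → catalyst intermediate C (k = 5170 M⁻¹ min⁻¹) Quenched substrate stands at 10.0% of the starting material at 5.00 d. A neighbouring flask shows one way for the forecast to be wrong: with 0.300 equiv of coupling partner, the ceiling becomes 30.0%. That flask gives 29.9% target, with coupling partner as the limiting reagent, 0% of it left, and 60.0% of the starting material still unreacted at 5.00 d.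

(The numbers in the tables come from a simulation with made-up constants; noise was put on by code.)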